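**Plan**

1. Numbering: C1 is the ring carbon carrying the hydroxyl and the undecanoyl group (ketone carbon C1′), C2 and C5 carry the acetates, C3=C4 is the ring alkene; the target is meso.
2. Retrosynthesis cuts, in order: the two acetate ester bonds, the C1–OH bond, the C5–H bond (C5 back to a ketone), the ring bond C2–C3, then C1=C2 (C2 from an orthoformate) and C1–C1′.
3. Enabling feature: with C5 as a carbonyl the ring reads C3=C4–C5(=O)–C1–C2, so the cyclopentene is the closure product of a cross-conjugated dienone C3=C4–C5(=O)–C1=C2 in which C2 already holds the oxygen of one acetate and C1 is activated by C1′=O.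
4. Forward: the open chain is joined first (C1–C1′ by enolate acylation, then C2 added as an alkoxymethylidene carbon); the only ring arises in step 4 by C2–C3 closure, a trimethylsilyl group on C3 fixing the alkene at C3=C4.
5. Stereochemistry: C2 forms as a racemate in the ring closure; the C1 hydroxyl enters anti to the C2 ether (step 5) and the C5 hydroxyl arises by hydride attack anti to the undecanoyl group and the C2 ether (step 6), which gives the meso pattern without absolute control.

Key step: step 4

Remark: the SMILES places both acetoxy groups cis to the undecanoyl group and trans to the tertiary hydroxyl, so the target is achiral and racemic intermediates suffice; the C2 oxygen is carried as a 2-naphthylmethyl ether, which should resist the Lewis acid of step 4 better than a 4-methoxybenzyl ether and still leaves with DDQ.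

**Route**

Step 1
Reactants: 1 (3E)-4-(trimethylsilyl)but-3-en-2-one; 2 undecanoyl chloride
Product: 4 (1E)-1-(trimethylsilyl)pentadec-1-ene-3,5-dione, via lithium dienolate 3 (not isolated)
Conditions: 1 (2 equiv), LiN(SiMe3)2 (2 equiv), THF, −78 °C; then 2 (1 equiv), −78 → 0 °C; aq. NH4Cl
Reagents that add atoms: none
Why: Claisen-type C-acylation of the kinetic lithium dienolate of a methyl ketone by an acid chloride, the second equivalent of enolate deprotonating the β-diketone as it forms so that O-acylation and double acylation are suppressed.

Step 2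
Reactants: 4 (1E)-1-(trimethylsilyl)pentadec-1-ene-3,5-dione; 5 triethyl orthoformate
Product: 6 (1E)-4-(ethoxymethylidene)-1-(trimethylsilyl)pentadec-1-ene-3,5-dione
Conditions: 5 (2 equiv), Ac2O (3 equiv), 120 °C, ethyl acetate distilled off
Reagents that add atoms: none
Why: Claisen alkoxymethylenation, in which the enol of the β-diketone attacks the diethoxycarbenium ion formed from the orthoformate in acetic anhydride and then loses ethanol, the standard entry to 2-(ethoxymethylidene)-1,3-dicarbonyl compounds; the vinylsilane should tolerate hot acetic acid.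

Step 3
Reactants: 6 (1E)-4-(ethoxymethylidene)-1-(trimethylsilyl)pentadec-1-ene-3,5-dione; 7 naphthalen-2-ylmethanol
Product: 8 (1E)-4-[(naphthalen-2-ylmethoxy)methylidene]-1-(trimethylsilyl)pentadec-1-ene-3,5-dione
Conditions: 7 (1.2 equiv), PPTS (cat.), toluene, 60 °C, reduced pressure (EtOH removed)
Reagents that add atoms: none
Why: Acid-catalysed addition–elimination at the enol ether carbon of a vinylogous ester (transetherification), an equilibrium that should be pulled to 8 by removal of the volatile ethanol.

Step 4
Reactants: 8 (1E)-4-[(naphthalen-2-ylmethoxy)methylidene]-1-(trimethylsilyl)pentadec-1-ene-3,5-dione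
Product: 10 rac-(4S,5S)-4-(naphthalen-2-ylmethoxy)-5-undecanoylcyclopent-2-en-1-one, via trimethylsilyl enol ether 9 (not isolated)
Conditions: Cu(OTf)2 (10 mol %), ClCH2CH2Cl, 0 °C → rt; cold pH 7 phosphate buffer; crude 10 used at once
Reagents that add atoms: none
Why: Proposed new method: Cu(OTf)2 should chelate the C5 and C1′ ketone oxygens of 8 and generate a 3-oxidopentadienyl cation over C3=C4–C5–C1=C2 in which C2 is an oxocarbenium carbon and C3 the nucleophilic ipso carbon of the vinylsilane; thermal conrotatory 4π electrocyclisation then forms the C2–C3 bond, the charge left at C4 is stabilised by the β-silicon, and transfer of Me3Si to a diketonate oxygen gives 9, fixes the alkene at C3=C4 and releases the catalyst. The closest known reactions are the silicon-directed Nazarov cyclisation of β-silyl divinyl ketones and the Cu(OTf)2-catalysed Nazarov cyclisation of alkylidene β-dicarbonyl compounds, neither of which has been shown with an oxygen substituent on the closing carbon. The cyclopentene ring closes by this single 4π conrotatory electrocyclisation of the pentadienyl cation, and the enol ether geometry should not matter because the push–pull C1=C2 bond rotates freely in the complexed cation and puts the ether oxygen on the outside of the U-shaped array. C2 is the only stereocentre that persists and, with no chiral element present, it forms as a racemate, which is enough for a meso target; C1 stays epimerisable (10 is largely enolised) and its keto form should place the undecanoyl group trans to the ether. The step needs control of the alkene position and retention of the C2–O bond: the first is secured by the trimethylsilyl group on C3, the second by the low stability of the 2-naphthylmethyl cation and by the antiaromatic cyclopentadienone that loss of the alcohol would produce.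

Step 5
Reactants: 10 rac-(4S,5S)-4-(naphthalen-2-ylmethoxy)-5-undecanoylcyclopent-2-en-1-one
Product: 11 rac-(4S,5S)-5-hydroxy-4-(naphthalen-2-ylmethoxy)-5-undecanoylcyclopent-2-en-1-one
Conditions: dimethyldioxirane (1.1 equiv, acetone solution), CH2Cl2, −40 → 0 °C
Reagents that add atoms: dimethyldioxirane, CC1(C)OO1
Why: Electrophilic α-hydroxylation of an enolised β-diketone by dimethyldioxirane (epoxidation of the enol, then opening to the α-hydroxy diketone), the oxygen reaching the planar C1 from the face anti to the neighbouring naphthylmethoxy group so that the new hydroxyl is trans to the C2 oxygen and the undecanoyl group cis to it.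

Step 6
Reactants: 11 rac-(4S,5S)-5-hydroxy-4-(naphthalen-2-ylmethoxy)-5-undecanoylcyclopent-2-en-1-one
Product: 12 rac-1-[(1S,2R,5S)-1,2-dihydroxy-5-(naphthalen-2-ylmethoxy)cyclopent-3-en-1-yl]undecan-1-one
Conditions: NaBH4 (1 equiv), CeCl3·7H2O (1.1 equiv), MeOH, −78 °C; aq. NH4Cl
Reagents that add atoms: none
Why: Luche reduction, in which the methoxyborohydrides formed with CeCl3 should add 1,2 to the conjugated ring ketone faster than to the hindered saturated side-chain ketone, hydride entering from the face of the small tertiary hydroxyl (anti to the undecanoyl group on C1 and to the ether on C2) so that the new C5 hydroxyl is cis to the C2 oxygen.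

Step 7
Reactants: 12 rac-1-[(1S,2R,5S)-1,2-dihydroxy-5-(naphthalen-2-ylmethoxy)cyclopent-3-en-1-yl]undecan-1-one
Product: 13 1-[(1r,2R,5S)-1,2,5-trihydroxycyclopent-3-en-1-yl]undecan-1-one (meso)
Conditions: DDQ (1.5 equiv), CH2Cl2/pH 7 phosphate buffer (10:1), 0 °C → rt
Reagents that add atoms: none
Why: Oxidative cleavage of a 2-naphthylmethyl ether by DDQ (hydride abstraction from the arylmethyl carbon, then hydrolysis of the oxocarbenium ion by the water present), which should outpace oxidation of the electron-poor allylic alcohol and leaves the C2–O bond and its configuration untouched.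

Step 8
Reactants: 13 1-[(1r,2R,5S)-1,2,5-trihydroxycyclopent-3-en-1-yl]undecan-1-one
Product: 14 (1R,2r,3S)-2-hydroxy-2-undecanoylcyclopent-4-ene-1,3-diyl diacetate (meso; CNP0208983.3)
Conditions: Ac2O (2.5 equiv), pyridine, DMAP (cat.), CH2Cl2, 0 °C → rt
Reagents that add atoms: acetic anhydride, CC(=O)OC(C)=O
Why: Pyridine/DMAP-mediated acetylation should esterify the two secondary allylic hydroxyls while the hindered tertiary α-ketol hydroxyl stays free, no stereocentre being touched.

**Compound list**

1 | (3E)-4-(trimethylsilyl)but-3-en-2-one | CC(=O)/C=C/[Si](C)(C)C | starting material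
2 | undecanoyl chloride | CCCCCCCCCCC(Cl)=O | starting material
3 | lithium (3E)-4-(trimethylsilyl)buta-1,3-dien-2-olate (not isolated) | [Li+].[O-]C(=C)/C=C/[Si](C)(C)C | intermediate
4 | (1E)-1-(trimethylsilyl)pentadec-1-ene-3,5-dione (largely enolised) | CCCCCCCCCCC(=O)CC(=O)/C=C/[Si](C)(C)C | intermediate
5 | triethyl orthoformate | CCOC(OCC)OCC | starting material
6 | (1E)-4-(ethoxymethylidene)-1-(trimethylsilyl)pentadec-1-ene-3,5-dione (both methylidene geometries expected; one drawn) | CCCCCCCCCCC(=O)/C(=C/OCC)C(=O)/C=C/[Si](C)(C)C | intermediate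
7 | naphthalen-2-ylmethanol | OCc1ccc2ccccc2c1 | starting material
8 | (1E)-4-[(naphthalen-2-ylmethoxy)methylidene]-1-(trimethylsilyl)pentadec-1-ene-3,5-dione (both methylidene geometries expected; one drawn) | CCCCCCCCCCC(=O)/C(=C/OCc1ccc2ccccc2c1)C(=O)/C=C/[Si](C)(C)C | intermediate
9 | 4-(naphthalen-2-ylmethoxy)-5-[1-(trimethylsilyloxy)undecylidene]cyclopent-2-en-1-one (racemic; enol ether geometry undefined; silyl drawn on the side-chain oxygen; not isolated) | CCCCCCCCCCC(O[Si](C)(C)C)=C1C(OCc2ccc3ccccc3c2)C=CC1=O | intermediate
10 | rac-(4S,5S)-4-(naphthalen-2-ylmethoxy)-5-undecanoylcyclopent-2-en-1-one (trans keto form of an enolised β-diketone) | CCCCCCCCCCC(=O)[C@@H]1[C@@H](OCc2ccc3ccccc3c2)C=CC1=O | intermediate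
11 | rac-(4S,5S)-5-hydroxy-4-(naphthalen-2-ylmethoxy)-5-undecanoylcyclopent-2-en-1-one (hydroxyl trans to the ether oxygen) | CCCCCCCCCCC(=O)[C@@]1(O)[C@@H](OCc2ccc3ccccc3c2)C=CC1=O | intermediate
12 | rac-1-[(1S,2R,5S)-1,2-dihydroxy-5-(naphthalen-2-ylmethoxy)cyclopent-3-en-1-yl]undecan-1-one (secondary hydroxyl cis to the ether, both trans to the tertiary hydroxyl) | CCCCCCCCCCC(=O)[C@@]1(O)[C@@H](OCc2ccc3ccccc3c2)C=C[C@H]1O | intermediate
13 | 1-[(1r,2R,5S)-1,2,5-trihydroxycyclopent-3-en-1-yl]undecan-1-one (meso; secondary hydroxyls cis to each other and to the undecanoyl group) | CCCCCCCCCCC(=O)[C@@]1(O)[C@@H](O)C=C[C@H]1O | intermediate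
14 | (1R,2r,3S)-2-hydroxy-2-undecanoylcyclopent-4-ene-1,3-diyl diacetate (meso; acetoxy groups cis to each other and to the undecanoyl group, trans to the hydroxyl) | CCCCCCCCCCC(=O)[C@@]1(O)[C@@H](OC(C)=O)C=C[C@H]1OC(C)=O | target

**Summary and risks**

Total steps: 8. Longest linear sequence: 8 steps (1 → 14).

Steps most likely to fail:

Step 4. The ether oxygen may stabilise the open cation so strongly that ring closure is slow. The copper-bound enol ether may then lose its arylmethyl group by ionisation, or the enolised product may drift by proton shift to the achiral 3-alkoxy-2-acylcyclopentenone. The fallback uses known chemistry, sets out from 7 and rejoins at 10. Alcohol 7 is added to trichloroacetonitrile (DBU cat., CH2Cl2, 0 °C) to give naphthalen-2-ylmethyl 2,2,2-trichloroacetimidate F1. F1 etherifies commercial racemic 4-hydroxycyclopent-2-en-1-one under TfOH catalysis (CH2Cl2, 0 °C) to give 4-(naphthalen-2-ylmethoxy)cyclopent-2-en-1-one F2. Kinetic deprotonation of F2 (LiN(SiMe3)2, THF, −78 °C, two equivalents of enolate per acid chloride) gives lithium 3-(naphthalen-2-ylmethoxy)cyclopenta-1,4-dien-1-olate F3, and C-acylation of F3 with acid chloride 2 should deliver 10.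

Step 6. Hydride addition to the side-chain ketone may compete with reduction of the ring ketone (loss of chemoselectivity). The fallback sets out from 11 and rejoins at 12. Both ketones are reduced on purpose (excess NaBH4, CeCl3·7H2O, MeOH, 0 °C) to 1-[1,2-dihydroxy-5-(naphthalen-2-ylmethoxy)cyclopent-3-en-1-yl]undecan-1-ol F4, with the ring configuration of 12 and a mixture at the side-chain carbinol. Bu2SnO in refluxing toluene with removal of water then engages the vicinal side-chain diol, the only hydroxyl pair able to span tin in a five-membered ring because the two ring hydroxyls are trans, as the dibutylstannylene acetal 2,2-dibutyl-4-decyl-6-(naphthalen-2-ylmethoxy)-1,3-dioxa-2-stannaspiro[4.4]non-7-en-9-ol F5. N-Bromosuccinimide (CHCl3, rt) oxidises the secondary tin alkoxide of F5 to the ketone and returns 12.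

Step 7. DDQ may dehydrogenate the free allylic alcohol at C5 back to the enone, or the arylmethyl oxocarbenium ion may be trapped by the cis C5 hydroxyl as a cyclic acetal, so that deprotection is slow or unselective. The fallback sets out from 12 and rejoins at 14. The C5 hydroxyl is acetylated first (Ac2O, pyridine, DMAP cat., 0 °C) to give rac-2-hydroxy-3-(naphthalen-2-ylmethoxy)-2-undecanoylcyclopent-4-en-1-yl acetate F6. DDQ in CH2Cl2/pH 7 buffer then removes the naphthylmethyl group from a substrate without an oxidisable alcohol and gives rac-2,3-dihydroxy-2-undecanoylcyclopent-4-en-1-yl acetate F7. Acetylation of the remaining secondary hydroxyl gives 14.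

**Further compounds**

F1 | step 4 | naphthalen-2-ylmethyl 2,2,2-trichloroacetimidate | ClC(Cl)(Cl)C(=N)OCc1ccc2ccccc2c1
F2 | step 4 | 4-(naphthalen-2-ylmethoxy)cyclopent-2-en-1-one (racemic) | O=C1CC(OCc2ccc3ccccc3c2)C=C1
F3 | step 4 | lithium 3-(naphthalen-2-ylmethoxy)cyclopenta-1,4-dien-1-olate (racemic) | [Li+].[O-]C1=CC(OCc2ccc3ccccc3c2)C=C1
F4 | step 6 | 1-[1,2-dihydroxy-5-(naphthalen-2-ylmethoxy)cyclopent-3-en-1-yl]undecan-1-ol (racemic; ring configuration as in 12; mixture at the side-chain carbinol) | CCCCCCCCCCC(O)[C@@]1(O)[C@@H](OCc2ccc3ccccc3c2)C=C[C@H]1O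
F5 | step 6 | 2,2-dibutyl-4-decyl-6-(naphthalen-2-ylmethoxy)-1,3-dioxa-2-stannaspiro[4.4]non-7-en-9-ol (stannylene acetal of F4) | CCCCCCCCCCC2O[Sn](CCCC)(CCCC)O[C@@]21[C@@H](OCc3ccc4ccccc4c3)C=C[C@H]1O
F6 | step 7 | rac-2-hydroxy-3-(naphthalen-2-ylmethoxy)-2-undecanoylcyclopent-4-en-1-yl acetate (relative configuration as in 12) | CCCCCCCCCCC(=O)[C@@]1(O)[C@@H](OCc2ccc3ccccc3c2)C=C[C@H]1OC(C)=O
F7 | step 7 | rac-2,3-dihydroxy-2-undecanoylcyclopent-4-en-1-yl acetate (relative configuration as in 13) | CCCCCCCCCCC(=O)[C@@]1(O)[C@@H](O)C=C[C@H]1OC(C)=O
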